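**Plan**
- Retrosynthetic cuts: (1) the ester C–O bond between O2' and the 3-methylbut-2-enoyl carbonyl; (2) the side-chain bond C1'–C2'; (3) the α-pyranone ring at C4–C4a and at the aryl ester bond O1–C2.
- Enabling feature: the side chain is an aryl acyloin. The ketone carbon C1' on coumarin C8 is bonded directly to the oxygen-bearing stereocentre C2', so two former aldehyde carbons sit head to head, one of them joined with reversed polarity.
- Forward order: the phenol of 1 is esterified with 2; the pyranone ring (the only ring made) closes by hydroarylation to formylcoumarin 4; 4 and methacrolein 5 are joined at C1'–C2'; the C2' hydroxyl is acylated last.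
- Stereochemistry: the single stereocentre C2' (S) is set in the carboligation by the enzyme active site and is not touched by the final O-acylation.

Key step: step 3

Remark: side-chain atoms are numbered C1' (carbonyl carbon on C8) to C4'; 1, 2, 5 and 7 are taken as purchased, and an (S)-selective carboligase variant is assumed to be obtainable by screening known ThDP enzymes.

Step 1
Reactants: 1 2-hydroxy-4,6-dimethoxybenzaldehyde; 2 propiolic acid (prop-2-ynoic acid)
Product: 3 2-formyl-3,5-dimethoxyphenyl prop-2-ynoate
Conditions: DCC (1.2 equiv), DMAP (5 mol %), CH2Cl2, 0 °C → rt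
Reagents that add atoms: none
Why: Steglich-type carbodiimide esterification, in which DCC turns 2 into an O-acylisourea that the phenol of 1 attacks, while the low temperature and the small amount of DMAP should suppress conjugate addition to the ynoate and leave the aldehyde untouched.

Step 2
Reactants: 3 2-formyl-3,5-dimethoxyphenyl prop-2-ynoate
Product: 4 5,7-dimethoxy-2-oxo-2H-chromene-8-carbaldehyde (5,7-dimethoxy-8-formylcoumarin)
Conditions: JohnPhosAu(MeCN)SbF6 (5 mol %), 1,2-dichloroethane, 60 °C
Reagents that add atoms: none
Why: Gold(I)-catalysed intramolecular hydroarylation of an aryl alkynoate (6-endo-dig, Friedel–Crafts type), in which the gold π-complex of the ynoate is attacked by the only free carbon ortho to the ester oxygen (ortho and para to the two methoxy groups, meta to the formyl group) and protodeauration closes the α-pyranone ring with the aldehyde at C8.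

Step 3
Reactants: 4 5,7-dimethoxy-2-oxo-2H-chromene-8-carbaldehyde; 5 methacrolein (2-methylprop-2-enal)
Product: 6 8-[(2S)-2-hydroxy-3-methylbut-3-enoyl]-5,7-dimethoxy-2H-chromen-2-one
Conditions: (S)-selective ThDP-dependent carboligase (benzoylformate decarboxylase variant from a screened panel, e.g. L461A/L476Q lineage), ThDP, MgSO4, potassium phosphate buffer pH 6.5, 20% v/v DMSO, 25 °C; 5 (3–5 equiv) fed in portions
Reagents that add atoms: none
Why: Proposed new method: the thiazolium C2 ylide of enzyme-bound ThDP adds to the formyl carbon of 4 and, after deprotonation, the resulting Breslow-type enamine (an acyl anion equivalent) attacks the carbonyl carbon of 5, after which proton transfer and release of the cofactor leave the aryl ketone C1' and the secondary alcohol C2'. The closest known reaction is the cross-acyloin carboligation of benzaldehydes as donors with acetaldehyde or propanal as acceptors to 2-hydroxy-1-arylalkan-1-ones by benzaldehyde lyase and benzoylformate decarboxylase, including variants that tolerate ortho-substituted donors or have an enlarged acceptor pocket; a donor flanked on both ortho positions and an α-branched enal acceptor have not been shown. No ring is closed. The new stereocentre C2' is controlled by the enzyme alone: with the isopropenyl group of 5 held in the S-pocket, antiparallel to the donor aryl group, the enamine reaches the carbonyl face that gives (S), the homologue of (S)-2-hydroxypropiophenone. The step needs cross- over homo-coupling, the aryl aldehyde as donor and 1,2- over 1,4-addition; 4 is too hindered to serve as acceptor and its aryl ring fits the donor site, while 5 is small enough to sit with its carbonyl at the active-site proton donors and its α-methyl group slows conjugate addition. The near-neutral buffer should spare the lactone, the β,γ-alkene and the enolisable C2'–H.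

Step 4
Reactants: 6 8-[(2S)-2-hydroxy-3-methylbut-3-enoyl]-5,7-dimethoxy-2H-chromen-2-one; 7 3-methylbut-2-enoyl chloride
Product: 8 (2S)-1-(5,7-dimethoxy-2-oxo-2H-chromen-8-yl)-3-methyl-1-oxobut-3-en-2-yl 3-methylbut-2-enoate (CNP0172360.1)
Conditions: pyridine (3 equiv), CH2Cl2, −20 → 0 °C
Reagents that add atoms: none
Why: O-acylation of a secondary alcohol with an acid chloride by way of the N-acylpyridinium ion (nucleophilic acyl substitution), so no bond to C2' is broken and the (S) configuration is retained; pyridine is too weak a base to enolise the aryl ketone or to turn 7 into the vinylketene that would give the deconjugated ester.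

**Compound list**
1 | 2-hydroxy-4,6-dimethoxybenzaldehyde | O=Cc1c(O)cc(OC)cc1OC | starting material
2 | propiolic acid (prop-2-ynoic acid) | C#CC(=O)O | starting material
3 | 2-formyl-3,5-dimethoxyphenyl prop-2-ynoate | C#CC(=O)Oc1cc(OC)cc(OC)c1C=O | intermediate
4 | 5,7-dimethoxy-2-oxo-2H-chromene-8-carbaldehyde | O=Cc1c(OC)cc(OC)c2ccc(=O)oc12 | intermediate
5 | methacrolein (2-methylprop-2-enal) | C=C(C)C=O | starting material
6 | 8-[(2S)-2-hydroxy-3-methylbut-3-enoyl]-5,7-dimethoxy-2H-chromen-2-one | C=C(C)[C@H](O)C(=O)c1c(OC)cc(OC)c2ccc(=O)oc12 | intermediate
7 | 3-methylbut-2-enoyl chloride | CC(C)=CC(=O)Cl | starting material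
8 | (2S)-1-(5,7-dimethoxy-2-oxo-2H-chromen-8-yl)-3-methyl-1-oxobut-3-en-2-yl 3-methylbut-2-enoate | C=C(C)[C@H](OC(=O)C=C(C)C)C(=O)c1c(OC)cc(OC)c2ccc(=O)oc12 | target

Total step count: 4
Longest linear sequence: 4 steps (1 → 3 → 4 → 6 → 8)

**Steps most likely to fail**

Step 3 (proposed new method). The formyl group, flanked on both sides, may not reach the cofactor ylide, so that no turnover occurs. The acceptor may bind in the parallel orientation and erode or reverse the facial selectivity. The enal may add 1,4 or inactivate the enzyme covalently. The fallback uses known chemistry and forms the same C1'–C2' bond with normal polarity. It sets out from 4, which is treated at −78 °C in a Brown alkoxyallylboration with the (Z)-γ-(methoxymethoxy)-β-methylallyl diisopinocampheylborane generated from 3-(methoxymethoxy)-2-methylprop-1-ene (s-BuLi, THF, −78 °C; then (+)-Ipc2BOMe, derived from (−)-α-pinene; then BF3·OEt2), followed by a non-oxidative ethanolamine work-up. Re-face attack on the aldehyde and the chair transition state of the Z-alkoxyallyl unit should give the syn adduct 8-[(1S,2S)-1-hydroxy-2-(methoxymethoxy)-3-methylbut-3-en-1-yl]-5,7-dimethoxy-2H-chromen-2-one F1. Dess–Martin oxidation of the benzylic carbinol (NaHCO3, CH2Cl2, 0 °C) should then give (S)-5,7-dimethoxy-8-[2-(methoxymethoxy)-3-methylbut-3-enoyl]-2H-chromen-2-one F2. Cleavage of the MOM ether with dilute HCl in methanol (0 °C → rt) comes back to the route at 6.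

Step 4. The base may remove the γ-hydrogen of the acid chloride (vinylketene formation, leading to the deconjugated 3-methylbut-3-enoate). It may also remove the doubly activated C2'–H, causing epimerisation or migration of the alkene into conjugation. The fallback esterifies with inversion under neutral conditions, with no acyl electrophile and no amine base. It sets out from 4 and 5, which are united as in step 3 but with wild-type (R)-selective benzaldehyde lyase, to give 8-[(2R)-2-hydroxy-3-methylbut-3-enoyl]-5,7-dimethoxy-2H-chromen-2-one F3. Mitsunobu esterification of F3 with 3-methylbut-2-enoic acid (PPh3, DIAD, THF, 0 °C) displaces the activated oxygen with inversion at C2' and comes back to the route at 8.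

Step 2. The formyl group deactivates the ring, so the Friedel–Crafts-type attack on the gold-activated alkyne may be outrun by hydration of the alkyne or cleavage of the aryl ester. The fallback builds the lactone from the formyl group of 1 and introduces the C8 aldehyde afterwards. It sets out from 1, which is heated with ethyl (triphenylphosphoranylidene)acetate in N,N-diethylaniline at reflux. Wittig olefination gives ethyl (E)-3-(2-hydroxy-4,6-dimethoxyphenyl)prop-2-enoate F4, which should isomerise and lactonise in the same flask to 5,7-dimethoxy-2H-chromen-2-one F5. Rieche formylation of F5 (Cl2CHOMe, TiCl4, CH2Cl2, 0 °C) is expected at C8, which is para to the 5-methoxy group and less hindered than C6 between two methoxy groups; this comes back to the route at 4, with any 6-formyl isomer to be separated.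

**Further compounds**
F1 | step 3 | 8-[(1S,2S)-1-hydroxy-2-(methoxymethoxy)-3-methylbut-3-en-1-yl]-5,7-dimethoxy-2H-chromen-2-one | C=C(C)[C@H](OCOC)[C@@H](O)c1c(OC)cc(OC)c2ccc(=O)oc12
F2 | step 3 | (S)-5,7-dimethoxy-8-[2-(methoxymethoxy)-3-methylbut-3-enoyl]-2H-chromen-2-one | C=C(C)[C@H](OCOC)C(=O)c1c(OC)cc(OC)c2ccc(=O)oc12
F3 | step 4 | 8-[(2R)-2-hydroxy-3-methylbut-3-enoyl]-5,7-dimethoxy-2H-chromen-2-one | C=C(C)[C@@H](O)C(=O)c1c(OC)cc(OC)c2ccc(=O)oc12
F4 | step 2 | ethyl (E)-3-(2-hydroxy-4,6-dimethoxyphenyl)prop-2-enoate | CCOC(=O)/C=C/c1c(O)cc(OC)cc1OC
F5 | step 2 | 5,7-dimethoxy-2H-chromen-2-one | COc1cc(OC)c2ccc(=O)oc2c1
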